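## Retrosynthetic overview

- **Feature:** in unit A (the half with the acetoxypropenyl chain, isochromene numbering) C7 carries a methyl group and an ester oxygen and lies between the C6 and C8 ketones of ring A. It is therefore C2 of (S)-lactic acid acylated twice on carbon, and ring A is never an arene. C7′ of unit B is the same carbon from (R)-lactic acid, with C6′ at the carbinol level.
- **Union:** Knoevenagel bond C5=CH between methylene dione 22 and enal 34, then removal of the aryl silyl ethers. Both orsellinates come from acid chloride 18 (on O7 through the alkoxide, on O6′ after cis-selective reduction of C6′).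
- **Second ring of each half (pyran):** O2–C3 by 6-endo-dig cycloisomerization of the C1 hydroxymethyl group onto the ynenone.
- **First ring of each half (carbocycle):** C5–C6 by vinylogous Dieckmann closure of an enynone dienolate onto the lactate dioxolanone with loss of pivalaldehyde (14 → 15; 26 → 27).
- **Precursors:** both from one achiral enal 9 (enol triflate 4 + enyne 6, Sonogashira) by aldol addition of the (S)- or (R)-lactate dioxolanone and oxidation.

Key step: step 11

Remarks on the chemistry: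
- Atom labels C1–C8a are the isochromene positions of the finished halves (primed for unit B). Compound names use their own locants. TBS = tert-butyldimethylsilyl, TES = triethylsilyl.
- The diones 15, 19–22, 27 and 29 are written as diketo forms; partial enolization towards C5 is assumed not to change the reactivity used.
- Precursor 14 is made as the (2Z) isomer (alkyne, not the C5 methyl, cis to the acyl group). Only the s-trans enone conformer gives a dienolate that can cyclize, and it is less strained when the slim alkyne faces C7.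
- (2E)-Pent-2-en-4-yn-1-ol and both lactic acids are taken as commercial.

## Route

Step 1
Reactants: 1 methyl 3-hydroxypropanoate
Product: 2 methyl 3-(TBSO)propanoate
Conditions: TBSCl, imidazole, CH2Cl2, 0 → 23 °C
Reagents that add atoms: tert-butyldimethylsilyl chloride (TBSCl), CC(C)(C)[Si](C)(C)Cl
Why: Silyl ether formation on the primary alcohol protects the future C1 oxygen against the bases and hydrides that follow.

Step 2
Reactants: 2 methyl 3-(TBSO)propanoate
Product: 3 methyl 2-(TBSOCH2)-3-oxobutanoate (racemic)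
Conditions: LiN(SiMe3)2 (2.1 equiv.), THF, −78 °C; AcCl, −78 °C; aq. NH4Cl
Reagents that add atoms: acetyl chloride, CC(Cl)=O
Why: Crossed Claisen acylation of the lithium ester enolate is fast at −78 °C, where loss of the beta-silyloxy group is slow, and the second equivalent of base stores the beta-keto ester as its chelated enolate until work-up.

Step 3
Reactants: 3 methyl 2-(TBSOCH2)-3-oxobutanoate
Product: 4 methyl (2Z)-2-(TBSOCH2)-3-(trifluoromethylsulfonyloxy)but-2-enoate
Conditions: NaH, Et2O, 0 °C; Tf2O, −78 → 0 °C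
Reagents that add atoms: trifluoromethanesulfonic anhydride (Tf2O), O=S(=O)(OS(=O)(=O)C(F)(F)F)C(F)(F)F
Why: O-Sulfonylation of the chelated sodium enolate (enol triflate formation) should place the triflate cis to the ester and gives the electrophile for cross-coupling.

Step 4
Reactants: 5 (2E)-pent-2-en-4-yn-1-ol
Product: 6 tert-butyl(dimethyl)[(2E)-pent-2-en-4-yn-1-yloxy]silane
Conditions: TBSCl, imidazole, CH2Cl2, 0 → 23 °C
Reagents that add atoms: tert-butyldimethylsilyl chloride (TBSCl), CC(C)(C)[Si](C)(C)Cl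
Why: Silyl ether formation masks the primary allylic alcohol of the side chain while the terminal alkyne stays free for coupling.

Step 5
Reactants: 4 enol triflate; 6 silylated enyne
Product: 7 methyl (2Z,6E)-8-(TBSO)-2-(TBSOCH2)-3-methylocta-2,6-dien-4-ynoate
Conditions: PdCl2(PPh3)2 (3 mol %), CuI (6 mol %), iPr2NH, THF, 23 °C
Reagents that add atoms: none
Why: Sonogashira coupling of the electron-poor enol triflate with the terminal enyne proceeds with retention at the tetrasubstituted alkene, so the alkyne ends up cis to the ester.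

Step 6
Reactants: 7 dienynoate
Product: 8 (2E,6E)-8-(TBSO)-2-(TBSOCH2)-3-methylocta-2,6-dien-4-yn-1-ol (same alkene geometry as 7)
Conditions: iBu2AlH (2.5 equiv.), CH2Cl2, −78 °C; Rochelle salt
Reagents that add atoms: none
Why: 1,2-Reduction of the conjugated ester by the aluminium hydride gives the allylic alcohol without touching the enyne or the silyl ethers.

Step 7
Reactants: 8 allylic alcohol
Product: 9 (2Z,6E)-8-(TBSO)-2-(TBSOCH2)-3-methylocta-2,6-dien-4-ynal
Conditions: MnO2, CH2Cl2, 23 °C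
Reagents that add atoms: none
Why: Allylic oxidation with MnO2 stops at the aldehyde and is neutral, so neither silyl migration between the two CH2O groups nor alkene isomerization is expected.

Step 8
Reactants: 10 (S)-lactic acid; 11 pivalaldehyde
Product: 12 (2S,5S)-2-tert-butyl-5-methyl-1,3-dioxolan-4-one
Conditions: TsOH·H2O (cat.), H2SO4 (cat.), pentane, reflux, Dean–Stark; crystallization, −78 °C
Reagents that add atoms: none
Why: Acid-catalysed acetalization with azeotropic removal of water gives mainly the cis dioxolanone, purified by crystallization, in which the tert-butyl acetal centre stores the lactate configuration (self-regeneration of stereocentres).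

Step 9
Reactants: 12 (2S,5S)-dioxolanone; 9 enal
Product: 13 (2S,5R)-2-tert-butyl-5-[(2Z,6E)-8-(TBSO)-2-(TBSOCH2)-1-hydroxy-3-methylocta-2,6-dien-4-yn-1-yl]-5-methyl-1,3-dioxolan-4-one (both carbinol epimers)
Conditions: LiN(iPr)2, THF, −78 °C; 9, −78 °C; AcOH
Reagents that add atoms: none
Why: Aldol addition of the lithium enolate of 12 should take place on the face opposite to the tert-butyl group, so C7 is formed with methyl cis to tert-butyl (net retention from (S)-lactate), while the carbinol centre need not be controlled because it is oxidized next.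

Step 10
Reactants: 13 aldol adduct
Product: 14 (2S,5R)-2-tert-butyl-5-[(2Z,6E)-8-(TBSO)-2-(TBSOCH2)-3-methylocta-2,6-dien-4-ynoyl]-5-methyl-1,3-dioxolan-4-one
Conditions: Dess–Martin periodinane, CH2Cl2, 0 → 23 °C
Reagents that add atoms: none
Why: Dess–Martin oxidation converts the hindered allylic carbinol into the C8 ketone under near-neutral conditions that avoid retro-aldol cleavage.

Step 11
Reactants: 14 acyl dioxolanone
Product: 15 (2S)-5-[(3E)-5-(TBSO)pent-3-en-1-yn-1-yl]-4-(TBSOCH2)-2-hydroxy-2-methylcyclohex-4-ene-1,3-dione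
Conditions: LiN(SiMe3)2 (2.5 equiv.), THF, −78 → 0 °C; AcOH
Reagents that add atoms: none
Why: Proposed new method: LiN(SiMe3)2 can only deprotonate the C5 methyl group of enynone 14 (C7 is quaternary, so there is no alpha′ hydrogen), giving the linear dienolate O–C8=C8a–C4a=C5, whose terminal carbon adds to the dioxolanone carbonyl (C6); the tetrahedral intermediate expels the acetal oxygen and the hemiacetal alkoxide then loses pivalaldehyde, which leaves the C7 alkoxide. The closest known reaction types are vinylogous Dieckmann condensations of gamma-deprotonated enones onto esters and acyl transfer from 5,5-disubstituted 1,3-dioxolan-4-ones to nucleophiles, which have not been combined in one ring closure. Ring A (C4a–C5–C6–C7–C8–C8a) closes in the 6-(enolendo)-exo-trig mode, and the only other carbon nucleophile of the dienolate, C8a, would have to form a four-membered ring. No stereocentre is created: C7 is quaternary, is not touched by the bond formation and keeps the configuration fixed in step 9. The step needs the dienolate in which C7 and C4a are cis about C8=C8a, which the (2Z) geometry of 14 should provide, because with the slim alkyne facing the acyl group the s-trans enone conformer is the one deprotonated, and a dienolate of the other geometry can still equilibrate by proton exchange with HN(SiMe3)2 on warming. The cyclized dione is deprotonated at C5 at once, which makes the sequence irreversible and turns C6 into an enolate carbon, so that acyloin-type ring contraction of the alpha-ketol is not expected.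

Step 12
Reactants: 16 orsellinic acid (2,4-dihydroxy-6-methylbenzoic acid)
Product: 17 tert-butyldimethylsilyl 2,4-bis(TBSO)-6-methylbenzoate
Conditions: TBSCl (3.5 equiv.), imidazole, DMF, 23 °C
Reagents that add atoms: tert-butyldimethylsilyl chloride (TBSCl), CC(C)(C)[Si](C)(C)Cl
Why: Exhaustive silylation covers both phenols and the carboxyl group in one operation (silyl ether and silyl ester formation).

Step 13
Reactants: 17 tris-silylated orsellinic acid
Product: 18 2,4-bis(TBSO)-6-methylbenzoyl chloride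
Conditions: (COCl)2, DMF (cat.), CH2Cl2, 0 → 23 °C
Reagents that add atoms: oxalyl chloride, O=C(Cl)C(Cl)=O
Why: The chloroiminium species from oxalyl chloride and DMF converts a silyl ester directly into the acid chloride with loss of TBSCl, so no HCl is formed that could cleave the aryl silyl ethers.

Step 14
Reactants: 15 ring A hydroxy dione; 18 acid chloride
Product: 19 (1S)-4-[(3E)-5-(TBSO)pent-3-en-1-yn-1-yl]-3-(TBSOCH2)-1-methyl-2,6-dioxocyclohex-3-en-1-yl 2,4-bis(TBSO)-6-methylbenzoate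
Conditions: LiN(SiMe3)2 (2.1 equiv.), THF, −78 °C; 18, −78 → −20 °C; AcOH
Reagents that add atoms: none
Why: In the dilithium salt of 15 the C7 alkoxide is the most basic oxygen and is acylated by the aroyl chloride (alkoxide esterification), while an aroyl group that lands on the dienolate oxygen can move on to O7 because the delocalized dienolate is the better leaving group.

Step 15
Reactants: 19 silylated ring A ester
Product: 20 (1S)-3-(hydroxymethyl)-4-[(3E)-5-hydroxypent-3-en-1-yn-1-yl]-1-methyl-2,6-dioxocyclohex-3-en-1-yl 2,4-bis(TBSO)-6-methylbenzoate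
Conditions: HF·pyridine, pyridine, THF, 0 °C
Reagents that add atoms: none
Why: Buffered HF should cleave the two primary alkyl silyl ethers much faster than the aryl silyl ethers of the electron-poor benzoate (selective desilylation).

Step 16
Reactants: 20 diol
Product: 21 (7S)-3-[(1E)-3-hydroxyprop-1-en-1-yl]-7-methyl-6,8-dioxo-5,6,7,8-tetrahydro-1H-isochromen-7-yl 2,4-bis(TBSO)-6-methylbenzoate
Conditions: AuCl(PPh3) (5 mol %), AgOTf (5 mol %), CH2Cl2, 23 °C
Reagents that add atoms: none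
Why: Gold-catalysed hydroalkoxylation of the alkyne (cycloisomerization) should follow the 6-endo-dig course because C3 is both the delta carbon of the ynenone and the alkyne carbon that carries the cation-stabilizing vinyl group, and only the C1 hydroxyl can reach it.

Step 17
Reactants: 21 unit A allylic alcohol
Product: 22 (7S)-3-[(1E)-3-acetoxyprop-1-en-1-yl]-7-methyl-6,8-dioxo-5,6,7,8-tetrahydro-1H-isochromen-7-yl 2,4-bis(TBSO)-6-methylbenzoate
Conditions: AcCl (1.1 equiv.), 2,4,6-collidine, CH2Cl2, −78 °C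
Reagents that add atoms: acetyl chloride, CC(Cl)=O
Why: The primary allylic alcohol is the only hydroxyl left and is acetylated under weakly basic conditions that do not enolize the dione (ester formation).

Step 18
Reactants: 23 (R)-lactic acid; 11 pivalaldehyde
Product: 24 (2R,5R)-2-tert-butyl-5-methyl-1,3-dioxolan-4-one
Conditions: TsOH·H2O (cat.), H2SO4 (cat.), pentane, reflux, Dean–Stark; crystallization, −78 °C
Reagents that add atoms: none
Why: The same acetalization as in step 8 gives the enantiomeric cis dioxolanone for unit B.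

Step 19
Reactants: 24 (2R,5R)-dioxolanone; 9 enal
Product: 25 (2R,5S)-2-tert-butyl-5-[(2Z,6E)-8-(TBSO)-2-(TBSOCH2)-1-hydroxy-3-methylocta-2,6-dien-4-yn-1-yl]-5-methyl-1,3-dioxolan-4-one (both carbinol epimers)
Conditions: LiN(iPr)2, THF, −78 °C; 9, −78 °C; AcOH
Reagents that add atoms: none
Why: Aldol addition anti to the tert-butyl group, as in step 9, sets C7′ in the configuration derived from (R)-lactate.

Step 20
Reactants: 25 aldol adduct
Product: 26 (2R,5S)-2-tert-butyl-5-[(2Z,6E)-8-(TBSO)-2-(TBSOCH2)-3-methylocta-2,6-dien-4-ynoyl]-5-methyl-1,3-dioxolan-4-one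
Conditions: Dess–Martin periodinane, CH2Cl2, 0 → 23 °C
Reagents that add atoms: none
Why: Dess–Martin oxidation of the allylic carbinol gives the C8′ ketone without retro-aldol cleavage.

Step 21
Reactants: 26 acyl dioxolanone (enantiomer of 14)
Product: 27 (2R)-5-[(3E)-5-(TBSO)pent-3-en-1-yn-1-yl]-4-(TBSOCH2)-2-hydroxy-2-methylcyclohex-4-ene-1,3-dione
Conditions: LiN(SiMe3)2 (2.5 equiv.), THF, −78 → 0 °C; AcOH
Reagents that add atoms: none
Why: Proposed new method: the closure of step 11 on the enantiomeric precursor, in which deprotonation of the C5′ methyl gives the dienolate, its terminal carbon attacks the dioxolanone carbonyl C6′ (6-(enolendo)-exo-trig), the acetal ring opens and pivalaldehyde is lost with C7′ untouched; the closest known reaction types are vinylogous Dieckmann condensations of gamma-deprotonated enones and acyl transfer from 5,5-disubstituted 1,3-dioxolan-4-ones.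

Step 22
Reactants: 27 (2R)-hydroxy dione
Product: 29 (2R)-5-[(3E)-5-(TBSO)pent-3-en-1-yn-1-yl]-4-(TBSOCH2)-2-methyl-2-(triethylsilyloxy)cyclohex-4-ene-1,3-dione, via bis(triethylsilyl) dienol ether 28 (not isolated)
Conditions: TESOTf (2.5 equiv.), 2,6-lutidine, CH2Cl2, −78 → 0 °C; MeOH, 0 °C
Reagents that add atoms: triethylsilyl trifluoromethanesulfonate (TESOTf), CC[Si](CC)(CC)OS(=O)(=O)C(F)(F)F
Why: The silyl triflate silylates the hindered tertiary hydroxyl and also the enolizable C6′ carbonyl, and brief methanolysis cleaves only the labile dienol silyl ether (silyl ether formation).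

Step 23
Reactants: 29 silyloxy dione
Product: 30 (5R,6R)-3-[(3E)-5-(TBSO)pent-3-en-1-yn-1-yl]-2-(TBSOCH2)-5-hydroxy-6-methyl-6-(triethylsilyloxy)cyclohex-2-en-1-one
Conditions: NaBH4, MeOH/THF, −78 → −40 °C
Reagents that add atoms: none
Why: Borohydride reduction of the saturated C6′ ketone, which is more electrophilic and less hindered than the ynenone carbonyl C8′, should occur anti to the pseudo-axial silyloxy group on C7′ (polar 1,2-induction), giving the C6′ hydroxyl cis to O7′, that is 6′R.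

Step 24
Reactants: 30 secondary alcohol; 18 acid chloride
Product: 31 (1R,6R)-3-[(3E)-5-(TBSO)pent-3-en-1-yn-1-yl]-4-(TBSOCH2)-6-methyl-5-oxo-6-(triethylsilyloxy)cyclohex-3-en-1-yl 2,4-bis(TBSO)-6-methylbenzoate
Conditions: DMAP, Et3N, CH2Cl2, 0 → 40 °C
Reagents that add atoms: none
Why: DMAP-catalysed acylation of the only free hydroxyl by the acid chloride installs the orsellinate on O6′ with retention at C6′ (esterification).

Step 25
Reactants: 31 silylated ring ester
Product: 32 (1R,6R)-6-hydroxy-4-(hydroxymethyl)-3-[(3E)-5-hydroxypent-3-en-1-yn-1-yl]-6-methyl-5-oxocyclohex-3-en-1-yl 2,4-bis(TBSO)-6-methylbenzoate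
Conditions: HF·pyridine, THF, 0 → 23 °C
Reagents that add atoms: none
Why: HF·pyridine removes the two primary silyl ethers and the tertiary triethylsilyl ether, while the aryl silyl ethers on the benzoate should react more slowly (desilylation).

Step 26
Reactants: 32 triol
Product: 33 (6R,7R)-7-hydroxy-3-[(1E)-3-hydroxyprop-1-en-1-yl]-7-methyl-8-oxo-5,6,7,8-tetrahydro-1H-isochromen-6-yl 2,4-bis(TBSO)-6-methylbenzoate
Conditions: AuCl(PPh3) (5 mol %), AgOTf (5 mol %), CH2Cl2, 23 °C
Reagents that add atoms: none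
Why: As in step 16, gold-catalysed 6-endo-dig hydroalkoxylation by the C1′ hydroxyl at the delta carbon of the ynenone closes the pyran (cycloisomerization).

Step 27
Reactants: 33 unit B allylic alcohol
Product: 34 (6R,7R)-7-hydroxy-7-methyl-8-oxo-3-[(1E)-3-oxoprop-1-en-1-yl]-5,6,7,8-tetrahydro-1H-isochromen-6-yl 2,4-bis(TBSO)-6-methylbenzoate
Conditions: MnO2, CH2Cl2, 23 °C
Reagents that add atoms: none
Why: MnO2 oxidizes only the primary allylic alcohol to the (E)-enal and leaves the tertiary alpha-ketol untouched (allylic oxidation).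

Step 28
Reactants: 22 unit A methylene dione; 34 unit B enal
Product: 35 tetrakis(TBS) ether of the target (all four phenols silylated)
Conditions: ethylenediammonium diacetate (10 mol %), 4 Å MS, CH2Cl2, 23 °C
Reagents that add atoms: none
Why: Knoevenagel condensation of the doubly activated C5 methylene of 22 with the aldehyde of 34 forms the C5=CH bond, and reversible amine addition should settle the new alkene as 5Z, the isomer in which the chain avoids the peri hydrogen on C4.

Step 29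
Reactants: 35 protected dimer
Product: 36 CNP0283591.2 (target)
Conditions: Bu4NF, AcOH (1:1), THF, 0 °C
Reagents that add atoms: none
Why: Fluoride cleaves the four aryl silyl ethers rapidly, and the acetic acid buffer keeps the phenoxides protonated so that the acetate, both orsellinates and the alpha-ketol should survive (desilylation).

## Compound list

1 | methyl 3-hydroxypropanoate | COC(=O)CCO | starting material
2 | methyl 3-(TBSO)propanoate | COC(=O)CCO[Si](C)(C)C(C)(C)C | intermediate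
3 | methyl 2-(TBSOCH2)-3-oxobutanoate (racemic) | COC(=O)C(CO[Si](C)(C)C(C)(C)C)C(C)=O | intermediate
4 | methyl (2Z)-2-(TBSOCH2)-3-(trifluoromethylsulfonyloxy)but-2-enoate | C/C(OS(=O)(=O)C(F)(F)F)=C(\CO[Si](C)(C)C(C)(C)C)C(=O)OC | intermediate
5 | (2E)-pent-2-en-4-yn-1-ol | C#C/C=C/CO | starting material
6 | tert-butyl(dimethyl)[(2E)-pent-2-en-4-yn-1-yloxy]silane | C#C/C=C/CO[Si](C)(C)C(C)(C)C | intermediate
7 | methyl (2Z,6E)-8-(TBSO)-2-(TBSOCH2)-3-methylocta-2,6-dien-4-ynoate | C/C(C#C/C=C/CO[Si](C)(C)C(C)(C)C)=C(\CO[Si](C)(C)C(C)(C)C)C(=O)OC | intermediate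
8 | (2E,6E)-8-(TBSO)-2-(TBSOCH2)-3-methylocta-2,6-dien-4-yn-1-ol | C/C(C#C/C=C/CO[Si](C)(C)C(C)(C)C)=C(\CO[Si](C)(C)C(C)(C)C)CO | intermediate
9 | (2Z,6E)-8-(TBSO)-2-(TBSOCH2)-3-methylocta-2,6-dien-4-ynal | C/C(C#C/C=C/CO[Si](C)(C)C(C)(C)C)=C(\CO[Si](C)(C)C(C)(C)C)C=O | intermediate
10 | (S)-lactic acid | C[C@H](O)C(=O)O | starting material
11 | pivalaldehyde | CC(C)(C)C=O | starting material
12 | (2S,5S)-2-tert-butyl-5-methyl-1,3-dioxolan-4-one | C[C@@H]1O[C@H](C(C)(C)C)OC1=O | intermediate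
13 | (2S,5R)-2-tert-butyl-5-[(2Z,6E)-8-(TBSO)-2-(TBSOCH2)-1-hydroxy-3-methylocta-2,6-dien-4-yn-1-yl]-5-methyl-1,3-dioxolan-4-one (carbinol epimers) | C/C(C#C/C=C/CO[Si](C)(C)C(C)(C)C)=C(/C(O)[C@@]1(C)O[C@H](C(C)(C)C)OC1=O)CO[Si](C)(C)C(C)(C)C | intermediate
14 | (2S,5R)-2-tert-butyl-5-[(2Z,6E)-8-(TBSO)-2-(TBSOCH2)-3-methylocta-2,6-dien-4-ynoyl]-5-methyl-1,3-dioxolan-4-one | C/C(C#C/C=C/CO[Si](C)(C)C(C)(C)C)=C(/C(=O)[C@@]1(C)O[C@H](C(C)(C)C)OC1=O)CO[Si](C)(C)C(C)(C)C | intermediate
15 | (2S)-5-[(3E)-5-(TBSO)pent-3-en-1-yn-1-yl]-4-(TBSOCH2)-2-hydroxy-2-methylcyclohex-4-ene-1,3-dione | O=C1CC(C#C/C=C/CO[Si](C)(C)C(C)(C)C)=C(CO[Si](C)(C)C(C)(C)C)C(=O)[C@@]1(C)O | intermediate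
16 | orsellinic acid (2,4-dihydroxy-6-methylbenzoic acid) | Cc1cc(O)cc(O)c1C(=O)O | starting material
17 | tert-butyldimethylsilyl 2,4-bis(TBSO)-6-methylbenzoate | Cc1cc(O[Si](C)(C)C(C)(C)C)cc(O[Si](C)(C)C(C)(C)C)c1C(=O)O[Si](C)(C)C(C)(C)C | intermediate
18 | 2,4-bis(TBSO)-6-methylbenzoyl chloride | Cc1cc(O[Si](C)(C)C(C)(C)C)cc(O[Si](C)(C)C(C)(C)C)c1C(Cl)=O | intermediate
19 | (1S)-4-[(3E)-5-(TBSO)pent-3-en-1-yn-1-yl]-3-(TBSOCH2)-1-methyl-2,6-dioxocyclohex-3-en-1-yl 2,4-bis(TBSO)-6-methylbenzoate | O=C1CC(C#C/C=C/CO[Si](C)(C)C(C)(C)C)=C(CO[Si](C)(C)C(C)(C)C)C(=O)[C@@]1(C)OC(=O)c1c(C)cc(O[Si](C)(C)C(C)(C)C)cc1O[Si](C)(C)C(C)(C)C | intermediate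
20 | (1S)-3-(hydroxymethyl)-4-[(3E)-5-hydroxypent-3-en-1-yn-1-yl]-1-methyl-2,6-dioxocyclohex-3-en-1-yl 2,4-bis(TBSO)-6-methylbenzoate | O=C1CC(C#C/C=C/CO)=C(CO)C(=O)[C@@]1(C)OC(=O)c1c(C)cc(O[Si](C)(C)C(C)(C)C)cc1O[Si](C)(C)C(C)(C)C | intermediate
21 | (7S)-3-[(1E)-3-hydroxyprop-1-en-1-yl]-7-methyl-6,8-dioxo-5,6,7,8-tetrahydro-1H-isochromen-7-yl 2,4-bis(TBSO)-6-methylbenzoate | OC/C=C/C1=CC2=C(CO1)C(=O)[C@@](C)(OC(=O)c1c(C)cc(O[Si](C)(C)C(C)(C)C)cc1O[Si](C)(C)C(C)(C)C)C(=O)C2 | intermediate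
22 | (7S)-3-[(1E)-3-acetoxyprop-1-en-1-yl]-7-methyl-6,8-dioxo-5,6,7,8-tetrahydro-1H-isochromen-7-yl 2,4-bis(TBSO)-6-methylbenzoate | CC(=O)OC/C=C/C1=CC2=C(CO1)C(=O)[C@@](C)(OC(=O)c1c(C)cc(O[Si](C)(C)C(C)(C)C)cc1O[Si](C)(C)C(C)(C)C)C(=O)C2 | intermediate
23 | (R)-lactic acid | C[C@@H](O)C(=O)O | starting material
24 | (2R,5R)-2-tert-butyl-5-methyl-1,3-dioxolan-4-one | C[C@H]1O[C@@H](C(C)(C)C)OC1=O | intermediate
25 | (2R,5S)-2-tert-butyl-5-[(2Z,6E)-8-(TBSO)-2-(TBSOCH2)-1-hydroxy-3-methylocta-2,6-dien-4-yn-1-yl]-5-methyl-1,3-dioxolan-4-one (carbinol epimers) | C/C(C#C/C=C/CO[Si](C)(C)C(C)(C)C)=C(/C(O)[C@]1(C)O[C@@H](C(C)(C)C)OC1=O)CO[Si](C)(C)C(C)(C)C | intermediate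
26 | (2R,5S)-2-tert-butyl-5-[(2Z,6E)-8-(TBSO)-2-(TBSOCH2)-3-methylocta-2,6-dien-4-ynoyl]-5-methyl-1,3-dioxolan-4-one | C/C(C#C/C=C/CO[Si](C)(C)C(C)(C)C)=C(/C(=O)[C@]1(C)O[C@@H](C(C)(C)C)OC1=O)CO[Si](C)(C)C(C)(C)C | intermediate
27 | (2R)-5-[(3E)-5-(TBSO)pent-3-en-1-yn-1-yl]-4-(TBSOCH2)-2-hydroxy-2-methylcyclohex-4-ene-1,3-dione | O=C1CC(C#C/C=C/CO[Si](C)(C)C(C)(C)C)=C(CO[Si](C)(C)C(C)(C)C)C(=O)[C@]1(C)O | intermediate
28 | (6R)-3-[(3E)-5-(TBSO)pent-3-en-1-yn-1-yl]-2-(TBSOCH2)-6-methyl-5,6-bis(triethylsilyloxy)cyclohexa-2,4-dien-1-one | CC[Si](CC)(CC)OC1=CC(C#C/C=C/CO[Si](C)(C)C(C)(C)C)=C(CO[Si](C)(C)C(C)(C)C)C(=O)[C@]1(C)O[Si](CC)(CC)CC | intermediate (not isolated)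
29 | (2R)-5-[(3E)-5-(TBSO)pent-3-en-1-yn-1-yl]-4-(TBSOCH2)-2-methyl-2-(triethylsilyloxy)cyclohex-4-ene-1,3-dione | O=C1CC(C#C/C=C/CO[Si](C)(C)C(C)(C)C)=C(CO[Si](C)(C)C(C)(C)C)C(=O)[C@]1(C)O[Si](CC)(CC)CC | intermediate
30 | (5R,6R)-3-[(3E)-5-(TBSO)pent-3-en-1-yn-1-yl]-2-(TBSOCH2)-5-hydroxy-6-methyl-6-(triethylsilyloxy)cyclohex-2-en-1-one | C(#C/C=C/CO[Si](C)(C)C(C)(C)C)C1=C(CO[Si](C)(C)C(C)(C)C)C(=O)[C@](C)(O[Si](CC)(CC)CC)[C@H](O)C1 | intermediate
31 | (1R,6R)-3-[(3E)-5-(TBSO)pent-3-en-1-yn-1-yl]-4-(TBSOCH2)-6-methyl-5-oxo-6-(triethylsilyloxy)cyclohex-3-en-1-yl 2,4-bis(TBSO)-6-methylbenzoate | C(#C/C=C/CO[Si](C)(C)C(C)(C)C)C1=C(CO[Si](C)(C)C(C)(C)C)C(=O)[C@](C)(O[Si](CC)(CC)CC)[C@H](OC(=O)c2c(C)cc(O[Si](C)(C)C(C)(C)C)cc2O[Si](C)(C)C(C)(C)C)C1 | intermediate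
32 | (1R,6R)-6-hydroxy-4-(hydroxymethyl)-3-[(3E)-5-hydroxypent-3-en-1-yn-1-yl]-6-methyl-5-oxocyclohex-3-en-1-yl 2,4-bis(TBSO)-6-methylbenzoate | C(#C/C=C/CO)C1=C(CO)C(=O)[C@](C)(O)[C@H](OC(=O)c2c(C)cc(O[Si](C)(C)C(C)(C)C)cc2O[Si](C)(C)C(C)(C)C)C1 | intermediate
33 | (6R,7R)-7-hydroxy-3-[(1E)-3-hydroxyprop-1-en-1-yl]-7-methyl-8-oxo-5,6,7,8-tetrahydro-1H-isochromen-6-yl 2,4-bis(TBSO)-6-methylbenzoate | OC/C=C/C1=CC2=C(CO1)C(=O)[C@](C)(O)[C@H](OC(=O)c1c(C)cc(O[Si](C)(C)C(C)(C)C)cc1O[Si](C)(C)C(C)(C)C)C2 | intermediate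
34 | (6R,7R)-7-hydroxy-7-methyl-8-oxo-3-[(1E)-3-oxoprop-1-en-1-yl]-5,6,7,8-tetrahydro-1H-isochromen-6-yl 2,4-bis(TBSO)-6-methylbenzoate | O=C/C=C/C1=CC2=C(CO1)C(=O)[C@](C)(O)[C@H](OC(=O)c1c(C)cc(O[Si](C)(C)C(C)(C)C)cc1O[Si](C)(C)C(C)(C)C)C2 | intermediate
35 | tetrakis(TBS) ether of the target (7S; 5Z; 6′R,7′R) | CC(=O)OC/C=C/C1=CC2=C(CO1)C(=O)[C@@](C)(OC(=O)c1c(C)cc(O[Si](C)(C)C(C)(C)C)cc1O[Si](C)(C)C(C)(C)C)C(=O)/C2=C\C=C\C1=CC2=C(CO1)C(=O)[C@](C)(O)[C@H](OC(=O)c1c(C)cc(O[Si](C)(C)C(C)(C)C)cc1O[Si](C)(C)C(C)(C)C)C2 | intermediate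
36 | CNP0283591.2: (7S,5Z)-3-[(1E)-3-acetoxyprop-1-enyl]-5-{(2E)-3-[(6R,7R)-6-(2,4-dihydroxy-6-methylbenzoyloxy)-7-hydroxy-7-methyl-8-oxo-5,6,7,8-tetrahydro-1H-isochromen-3-yl]prop-2-enylidene}-7-methyl-6,8-dioxo-5,6,7,8-tetrahydro-1H-isochromen-7-yl 2,4-dihydroxy-6-methylbenzoate | CC(=O)OC/C=C/C1=CC2=C(CO1)C(=O)[C@@](C)(OC(=O)c1c(C)cc(O)cc1O)C(=O)/C2=C\C=C\C1=CC2=C(CO1)C(=O)[C@](C)(O)[C@H](OC(=O)c1c(C)cc(O)cc1O)C2 | target

## Summary

Total step count: 29.
Longest linear sequence: 17 steps (steps 1–3, 5–7 and 19–29).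

Steps most likely to fail:

1. **Step 11** (vinylogous Dieckmann closure onto the dioxolanone). The methyl group may be deprotonated too slowly, or the dienolate may form with the geometry that cannot reach C6 or at the remote silyloxymethylene. Proton transfer may then be too slow to correct this before the acetal ester is consumed in other ways, and released pivalaldehyde may add to the product enolate. Fallback with known chemistry, setting out from 13 and coming back at 15: the dioxolanone of 13 would be opened with K2CO3 in MeOH to the dihydroxy methyl ester F1. The allylic carbinol would be oxidized with Dess–Martin periodinane to the hydroxy keto ester F2, and the tertiary hydroxyl silylated (TMSOTf, 2,6-lutidine) to the trimethylsilyl ether F3. Ring A would then be closed by a conventional vinylogous Dieckmann condensation of the gamma-dienolate onto the methyl ester (LiN(SiMe3)2, THF, −78 → 0 °C) to give the silyloxy dione F4. Its trimethylsilyl ether would be removed with citric acid in MeOH to give 15.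

2. **Step 21** (the same closure in the enantiomeric series). The same processes may intervene. Fallback with known chemistry, setting out from 25 and coming back at 29: methanolysis of 25 (K2CO3, MeOH) to the dihydroxy methyl ester F5, Dess–Martin oxidation to the hydroxy keto ester F6, and silylation (TESOTf, 2,6-lutidine) to the triethylsilyl ether F7. Vinylogous Dieckmann condensation onto the methyl ester (LiN(SiMe3)2, THF) would give 29 directly, so that steps 21 and 22 are bypassed.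

3. **Step 23** (reduction of C6′). Hydride may be delivered syn to the silyloxy group (poor facial selectivity), or enolization of the dione towards C5′ may stall the reduction. Fallback, setting out from 29 and coming back at 31: whatever (5S) alcohol F8 is formed in the reduction would be separated and esterified with inversion under Mitsunobu conditions (PPh3, DIAD, toluene) with 2,4-bis(TBSO)-6-methylbenzoic acid F9. F9 would be obtained from 17 by hydrolysis of the silyl ester (AcOH, THF, H2O). Both epimers of the reduction would then converge on 31.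

## Further compounds

F1 | step 11 | methyl (2R,4Z,8E)-10-(TBSO)-4-(TBSOCH2)-2,3-dihydroxy-2,5-dimethyldeca-4,8-dien-6-ynoate (carbinol epimers) | C/C(C#C/C=C/CO[Si](C)(C)C(C)(C)C)=C(/C(O)[C@@](C)(O)C(=O)OC)CO[Si](C)(C)C(C)(C)C
F2 | step 11 | methyl (2R,4Z,8E)-10-(TBSO)-4-(TBSOCH2)-2-hydroxy-2,5-dimethyl-3-oxodeca-4,8-dien-6-ynoate | C/C(C#C/C=C/CO[Si](C)(C)C(C)(C)C)=C(/C(=O)[C@@](C)(O)C(=O)OC)CO[Si](C)(C)C(C)(C)C
F3 | step 11 | methyl (2R,4Z,8E)-10-(TBSO)-4-(TBSOCH2)-2,5-dimethyl-3-oxo-2-(trimethylsilyloxy)deca-4,8-dien-6-ynoate | C/C(C#C/C=C/CO[Si](C)(C)C(C)(C)C)=C(/C(=O)[C@@](C)(O[Si](C)(C)C)C(=O)OC)CO[Si](C)(C)C(C)(C)C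
F4 | step 11 | (2S)-5-[(3E)-5-(TBSO)pent-3-en-1-yn-1-yl]-4-(TBSOCH2)-2-methyl-2-(trimethylsilyloxy)cyclohex-4-ene-1,3-dione | O=C1CC(C#C/C=C/CO[Si](C)(C)C(C)(C)C)=C(CO[Si](C)(C)C(C)(C)C)C(=O)[C@@]1(C)O[Si](C)(C)C
F5 | step 21 | methyl (2S,4Z,8E)-10-(TBSO)-4-(TBSOCH2)-2,3-dihydroxy-2,5-dimethyldeca-4,8-dien-6-ynoate (carbinol epimers) | C/C(C#C/C=C/CO[Si](C)(C)C(C)(C)C)=C(/C(O)[C@](C)(O)C(=O)OC)CO[Si](C)(C)C(C)(C)C
F6 | step 21 | methyl (2S,4Z,8E)-10-(TBSO)-4-(TBSOCH2)-2-hydroxy-2,5-dimethyl-3-oxodeca-4,8-dien-6-ynoate | C/C(C#C/C=C/CO[Si](C)(C)C(C)(C)C)=C(/C(=O)[C@](C)(O)C(=O)OC)CO[Si](C)(C)C(C)(C)C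
F7 | step 21 | methyl (2S,4Z,8E)-10-(TBSO)-4-(TBSOCH2)-2,5-dimethyl-3-oxo-2-(triethylsilyloxy)deca-4,8-dien-6-ynoate | C/C(C#C/C=C/CO[Si](C)(C)C(C)(C)C)=C(/C(=O)[C@](C)(O[Si](CC)(CC)CC)C(=O)OC)CO[Si](C)(C)C(C)(C)C
F8 | step 23 | (5S,6R)-3-[(3E)-5-(TBSO)pent-3-en-1-yn-1-yl]-2-(TBSOCH2)-5-hydroxy-6-methyl-6-(triethylsilyloxy)cyclohex-2-en-1-one | C(#C/C=C/CO[Si](C)(C)C(C)(C)C)C1=C(CO[Si](C)(C)C(C)(C)C)C(=O)[C@](C)(O[Si](CC)(CC)CC)[C@@H](O)C1
F9 | step 23 | 2,4-bis(TBSO)-6-methylbenzoic acid | Cc1cc(O[Si](C)(C)C(C)(C)C)cc(O[Si](C)(C)C(C)(C)C)c1C(=O)O
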